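**Retrosynthetic overview**
- The strategy rests on the 2-methylcyclopent-2-enone fused to the seven-membered ring at C1–C5 (C3 ketone, C4 methyl on the C4=C5 alkene, C2 methylene, sp3 C1–H). After ester hydrolysis it is an isomer of a tertiary C4 propargylic pivalate (C3≡C2) sitting on the C5=C1 alkene of a cycloheptene, so the five-membered ring is cut at C1–C2 (gold Rautenstrauch pentannulation).
- Target ⇐ 8,11-diol (C8 methacrylation, then C11 acetylation) ⇐ O8/O11-acetonide enone ⇐ tertiary propargylic pivalate (key step).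
- Pivalate ⇐ alkenyl ynone (methyl addition sets C4) ⇐ Weinreb amide ⇐ enoate ⇐ enol triflate ⇐ β-keto ester ⇐ all-cis cyclohexanone + ethyl diazoacetate (ring expansion inserting C5).
- All-cis cyclohexanone ⇐ (R)-carvone (supplies C7): isopropenyl hydration, deconjugation, hydroxyl-directed epoxidation and epoxide opening (C8–O cis to C7), acetonide, convex-face hydrogenation (C10).
- Ring order: six-membered ring from carvone, seven-membered ring by one-carbon expansion, five-membered ring last.

Key step: step 13

Remark: intermediates carry the guaiane atom labels of the target (carvone C1, C2, C3, C4, C5, C6 become C1, C10, C9, C8, C7, C6; the carbon inserted in step 6 is C5), and "acetonide" always means the isopropylidene acetal bridging O8 and O11.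

**Step 1**
Reactants: 1 (R)-carvone
Product: 2 (R)-8-hydroxycarvotanacetone
Conditions: Co(acac)2 (20 mol %), PhSiH3, O2 (1 atm), THF, rt
Reagents that add atoms: dioxygen, O=O
Why: Mukaiyama hydration, in which a cobalt hydride transfers a hydrogen atom to the electron-rich 1,1-disubstituted alkene and the tertiary radical is trapped by O2 and reduced, should give the Markovnikov tertiary alcohol (future C11–OH) while the electron-poor enone alkene stays untouched; no stereocenter is formed.

**Step 2**
Reactants: 2 (R)-8-hydroxycarvotanacetone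
Product: 4 (5S)-5-(2-hydroxypropan-2-yl)-2-methylcyclohex-3-en-1-one as its C2 epimers, via dipotassium dienolate 3 (not isolated)
Conditions: KOtBu (5 equiv), tBuOH/THF, rt; inverse quench into cold 10% aq. AcOH; crude used at once
Reagents that add atoms: none
Why: Base-mediated deconjugation of a cyclohexenone should work because equilibration with excess alkoxide gives the through-conjugated dienolate (loss of a γ-hydrogen at C8) and kinetic protonation at the α-carbon then places the alkene at C9=C8, homoallylic to the C11 hydroxyl; the C10 centre created here is erased again in step 3.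

**Step 3**
Reactants: 4 (5S)-5-(2-hydroxypropan-2-yl)-2-methylcyclohex-3-en-1-one
Product: 6 (4R,5S)-4-hydroxy-5-(2-hydroxypropan-2-yl)-2-methylcyclohex-2-en-1-one, via syn-epoxy ketone 5 (not isolated)
Conditions: VO(acac)2 (5 mol %), tBuOOH (decane), CH2Cl2, 0 °C → rt; then Et3N, rt
Reagents that add atoms: tert-butyl hydroperoxide, CC(C)(C)OO
Why: Hydroxyl-directed vanadium-catalysed epoxidation of a homoallylic alcohol delivers oxygen from the vanadate ester of C11–OH to the alkene face syn to the C7 side chain, and E1cB opening of the β,γ-epoxy ketone by Et3N restores the enone with the C8 hydroxyl cis to C7 (C8 set by the directing group).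

**Step 4**
Reactants: 6 (4R,5S)-4-hydroxy-5-(2-hydroxypropan-2-yl)-2-methylcyclohex-2-en-1-one
Product: 7 acetonide enone, (4aS,8aR)-2,2,4,4,7-pentamethyl-4a,5-dihydro-4H-benzo[d][1,3]dioxin-6(8aH)-one
Conditions: 2-methoxypropene, PPTS (cat.), CH2Cl2, 0 °C → rt
Reagents that add atoms: 2-methoxypropene, COC(C)=C
Why: Acid-catalysed acetal exchange should close the six-membered isopropylidene acetal across the cis-1,3-diol, protecting both hydroxyls in one operation and walling off one face of the enone as a cis-fused 1,3-dioxane.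

**Step 5**
Reactants: 7 acetonide enone
Product: 8 all-cis ketone, (4aS,7S,8aR)-2,2,4,4,7-pentamethylhexahydro-4H-benzo[d][1,3]dioxin-6(5H)-one
Conditions: H2 (1 atm), Pd/C (5%), EtOAc, rt
Reagents that add atoms: none
Why: Heterogeneous catalytic hydrogenation should add both hydrogens to the convex face of the cis-fused bicycle, opposite the dioxane ring, so the C10 methyl ends cis to O8 and C11 under kinetic control (no base contact afterwards, to avoid α-epimerisation).

**Step 6**
Reactants: 8 all-cis ketone; 9 ethyl diazoacetate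
Product: 10 ethyl (3S,5R,6S)-5-hydroxy-6-(2-hydroxypropan-2-yl)-3-methyl-2-oxocycloheptane-1-carboxylate acetonide (C1 epimers and enol)
Conditions: BF3·OEt2, Et2O, −20 → 0 °C
Reagents that add atoms: ethyl diazoacetate (9), CCOC(=O)C=[N+]=[N-]
Why: Lewis acid-promoted diazoacetate homologation of a ketone (Büchner–Curtius–Schlotterbeck, Tiffeneau–Demjanov-type) adds the diazo carbon to the C1 carbonyl and migrates the less substituted α-carbon C6 with loss of N2, inserting the ester-bearing C5 between C1 and C6; the new C5 centre is irrelevant because it becomes sp2.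

**Step 7**
Reactants: 10 β-keto ester
Product: 11 ethyl (3S,5R,6S)-5-hydroxy-6-(2-hydroxypropan-2-yl)-3-methyl-2-(trifluoromethylsulfonyloxy)cyclohept-1-ene-1-carboxylate acetonide
Conditions: Tf2O, iPr2NEt, CH2Cl2, −78 °C
Reagents that add atoms: triflic anhydride, O=S(=O)(OS(=O)(=O)C(F)(F)F)C(F)(F)F
Why: O-Sulfonylation of the β-keto ester enol, which can only form toward the doubly activated C5, should give the C1=C5 enol triflate regiospecifically and leave the C10 centre untouched.

**Step 8**
Reactants: 11 enol triflate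
Product: 12 ethyl (3S,5R,6S)-5-hydroxy-6-(2-hydroxypropan-2-yl)-3-methylcyclohept-1-ene-1-carboxylate acetonide
Conditions: Pd(OAc)2 (5 mol %), PPh3, HCO2H, Bu3N, DMF, 60 °C
Reagents that add atoms: none
Why: Palladium-catalysed formate reduction of an enol triflate (oxidative addition to zerovalent palladium, decarboxylation of formate to the palladium hydride, reductive elimination) should replace OTf on C1 by hydrogen and leave the conjugated C5=C1 enoate.

**Step 9**
Reactants: 12 enoate
Product: 13 (3S,5R,6S)-5-hydroxy-6-(2-hydroxypropan-2-yl)-N-methoxy-N,3-dimethylcyclohept-1-ene-1-carboxamide acetonide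
Conditions: MeNH(OMe)·HCl, iPrMgCl, THF, −20 → 0 °C
Reagents that add atoms: N,O-dimethylhydroxylamine hydrochloride, CNOC.Cl
Why: Direct aminolysis of the ester by the chloromagnesium amide of N,O-dimethylhydroxylamine should give the Weinreb amide, which lets two different carbon nucleophiles be added to C4 one after the other.

**Step 10**
Reactants: 13 Weinreb amide; 14 trimethylsilylacetylene
Product: 15 1-[(3S,5R,6S)-5-hydroxy-6-(2-hydroxypropan-2-yl)-3-methylcyclohept-1-en-1-yl]-3-(trimethylsilyl)prop-2-yn-1-one acetonide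
Conditions: n-BuLi, THF, −78 °C; then 13, −78 → −20 °C; sat. aq. NH4Cl at −78 °C
Reagents that add atoms: trimethylsilylacetylene (14), C#C[Si](C)(C)C
Why: Weinreb ketone synthesis with a lithium acetylide should install C3 and C2 as the ynone, over-addition being prevented by N,O-chelation until the cold quench.

**Step 11**
Reactants: 15 ynone; 16 methyllithium
Product: 18 (2S)-2-[(3S,5R,6S)-5-hydroxy-6-(2-hydroxypropan-2-yl)-3-methylcyclohept-1-en-1-yl]but-3-yn-2-ol acetonide, via silylated lithium alkoxide 17 (not isolated)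
Conditions: 16 (Et2O), THF, −78 °C; then MeOH, K2CO3 (cat.), 0 °C → rt
Reagents that add atoms: methyllithium (16), [Li]C
Why: 1,2-Addition of an organolithium to the ynone followed by methanolysis of the alkynyl C–Si bond should give the terminal tertiary propargylic alcohol; C4 is set by substrate control, attack on the s-trans ynone from the ring face opposite the C7, C8 and C10 substituents being expected to favour the 4S carbinol, and the C4 epimer is removed by chromatography at this stage.

**Step 12**
Reactants: 18 tertiary propargylic alcohol; 19 pivaloyl chloride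
Product: 21 (2S)-2-[(3S,5R,6S)-5-hydroxy-6-(2-hydroxypropan-2-yl)-3-methylcyclohept-1-en-1-yl]but-3-yn-2-yl pivalate acetonide, via lithium alkoxide 20 (not isolated)
Conditions: LiN(SiMe3)2 (1.05 equiv), THF, −78 °C; then 19, −78 → 0 °C
Reagents that add atoms: pivaloyl chloride (19), CC(C)(C)C(=O)Cl
Why: O-Acylation of the pre-formed lithium tertiary alkoxide (one equivalent of amide base removes O–H before the alkyne C–H) should give the hindered tertiary propargylic pivalate without touching the C4 configuration.

**Step 13**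
Reactants: 21 tertiary propargylic pivalate
Product: 23 (1R,7S,8R,10S)-8,11-(isopropylidenedioxy)guai-4-en-3-one (8β-O and 1βH), via cyclopentadienyl pivalate 22 (not isolated)
Conditions: Ph3PAuCl (5 mol %), AgSbF6 (5 mol %), MeCN with 2 equiv H2O, −20 °C → rt
Reagents that add atoms: none
Why: Cationic monovalent gold (Ph3PAu+) binds the terminal alkyne, the pivalate carbonyl oxygen adds to C3 (5-exo-dig) and, as the C4–O bond breaks, the vinylgold carbon C2 bonds to C1 of the C5=C1 alkene, i.e. a 1,2-acyloxy shift merged with a Nazarov-like 4π closure of the C2–C3–C4–C5–C1 pentadienyl cation; loss of gold gives dienyl pivalate 22, which water hydrolyses to the C3 ketone conjugated with the C4=C5 alkene. The closest known reaction is the gold-catalysed Rautenstrauch rearrangement of 1-ethynyl-2-propenyl pivalates, which is established for cycloalkenyl substrates. The five-membered ring is closed by the single C1–C2 bond in a conrotatory 4π electrocyclisation (formally 5-endo). The only new stereocenter, C1, is set by transfer of chirality from C4 (C–C bond formation anti to the leaving oxygen in a helical transition state) and by the C10 methyl, which shields the same face as the leaving oxygen in the 4S epimer, so C2 adds trans to C14 and H1 ends β. The step needs 1,2- instead of 1,3-acyloxy migration, secured by the terminal alkyne, and cyclisation faster than ionisation–elimination of the tertiary ester, favoured by the pivalate, the nitrile solvent and low temperature; partial loss of the acetonide would be harmless because step 14 removes it.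

**Step 14**
Reactants: 23 acetonide enone
Product: 24 (1R,7S,8R,10S)-8,11-dihydroxyguai-4-en-3-one
Conditions: AcOH/H2O (4:1), 40 °C
Reagents that add atoms: none
Why: Acid-catalysed hydrolysis of the isopropylidene acetal should free the secondary C8 and tertiary C11 hydroxyls, the enone and the C1 centre being stable to weak aqueous acid.

**Step 15**
Reactants: 24 diol; 25 methacryloyl chloride
Product: 26 (1R,7S,8R,10S)-11-hydroxy-8-(methacryloyloxy)guai-4-en-3-one
Conditions: 25 (1.2 equiv), Et3N, DMAP (cat.), BHT (trace), CH2Cl2, −20 → 0 °C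
Reagents that add atoms: methacryloyl chloride (25), C=C(C)C(=O)Cl
Why: Nucleophile-catalysed O-acylation should discriminate sterically between the secondary C8 hydroxyl, which reacts with retention at C8, and the tertiary C11 hydroxyl, which does not react under these conditions.

**Step 16**
Reactants: 26 hydroxy methacrylate; 27 acetic anhydride
Product: 28 (1R,7S,8R,10S)-11-acetoxy-8-(methacryloyloxy)guai-4-en-3-one (CNP0318307.1)
Conditions: 27 (excess), DMAP (1 equiv), Et3N, BHT (trace), CH2Cl2, 35 °C
Reagents that add atoms: acetic anhydride (27), CC(=O)OC(C)=O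
Why: DMAP-catalysed acetylation through the N-acetylpyridinium ion is the standard esterification of a hindered tertiary alcohol and should leave the methacrylate, the enone and all four stereocenters untouched, giving the target.

**Compound list**
1 | (R)-carvone | CC1=CC[C@H](CC1=O)C(C)=C | starting material
2 | (R)-8-hydroxycarvotanacetone, (5R)-5-(2-hydroxypropan-2-yl)-2-methylcyclohex-2-en-1-one | CC1=CC[C@H](CC1=O)C(C)(C)O | intermediate
3 | dipotassium (5S)-2-methyl-5-(2-oxidopropan-2-yl)cyclohexa-1,3-dien-1-olate (not isolated) | CC1=C([O-])C[C@@H](C=C1)C(C)(C)[O-].[K+].[K+] | intermediate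
4 | (5S)-5-(2-hydroxypropan-2-yl)-2-methylcyclohex-3-en-1-one, both C2 epimers | CC1C=C[C@H](CC1=O)C(C)(C)O | intermediate
5 | 3,4-epoxy-5-(2-hydroxypropan-2-yl)-2-methylcyclohexan-1-one, epoxide oxygen cis to the side chain, both C2 epimers (not isolated) | CC1C(=O)C[C@H](C(C)(C)O)[C@@H]2O[C@H]12 | intermediate
6 | (4R,5S)-4-hydroxy-5-(2-hydroxypropan-2-yl)-2-methylcyclohex-2-en-1-one (4-OH cis to the side chain) | O[C@@H]1C=C(C)C(=O)C[C@@H]1C(C)(C)O | intermediate
7 | (4aS,8aR)-2,2,4,4,7-pentamethyl-4a,5-dihydro-4H-benzo[d][1,3]dioxin-6(8aH)-one (acetonide of 6) | CC1(C)O[C@@H]2C=C(C)C(=O)C[C@@H]2C(C)(C)O1 | intermediate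
8 | (4aS,7S,8aR)-2,2,4,4,7-pentamethylhexahydro-4H-benzo[d][1,3]dioxin-6(5H)-one (all-cis) | CC1(C)O[C@@H]2C[C@H](C)C(=O)C[C@@H]2C(C)(C)O1 | intermediate
9 | ethyl diazoacetate | CCOC(=O)C=[N+]=[N-] | starting material
10 | ethyl (3S,5R,6S)-5-hydroxy-6-(2-hydroxypropan-2-yl)-3-methyl-2-oxocycloheptane-1-carboxylate acetonide (C1 epimers and enol) | CC1(C)O[C@@H]2C[C@H](C)C(=O)C(C(=O)OCC)C[C@@H]2C(C)(C)O1 | intermediate
11 | ethyl (3S,5R,6S)-5-hydroxy-6-(2-hydroxypropan-2-yl)-3-methyl-2-(trifluoromethylsulfonyloxy)cyclohept-1-ene-1-carboxylate acetonide | CC1(C)O[C@@H]2C[C@H](C)C(OS(=O)(=O)C(F)(F)F)=C(C(=O)OCC)C[C@@H]2C(C)(C)O1 | intermediate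
12 | ethyl (3S,5R,6S)-5-hydroxy-6-(2-hydroxypropan-2-yl)-3-methylcyclohept-1-ene-1-carboxylate acetonide | CC1(C)O[C@@H]2C[C@H](C)C=C(C(=O)OCC)C[C@@H]2C(C)(C)O1 | intermediate
13 | (3S,5R,6S)-5-hydroxy-6-(2-hydroxypropan-2-yl)-N-methoxy-N,3-dimethylcyclohept-1-ene-1-carboxamide acetonide | CC1(C)O[C@@H]2C[C@H](C)C=C(C(=O)N(C)OC)C[C@@H]2C(C)(C)O1 | intermediate
14 | trimethylsilylacetylene | C#C[Si](C)(C)C | starting material
15 | 1-[(3S,5R,6S)-5-hydroxy-6-(2-hydroxypropan-2-yl)-3-methylcyclohept-1-en-1-yl]-3-(trimethylsilyl)prop-2-yn-1-one acetonide | CC1(C)O[C@@H]2C[C@H](C)C=C(C(=O)C#C[Si](C)(C)C)C[C@@H]2C(C)(C)O1 | intermediate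
16 | methyllithium | [Li]C | starting material
17 | lithium (2R)-2-[(3S,5R,6S)-5-hydroxy-6-(2-hydroxypropan-2-yl)-3-methylcyclohept-1-en-1-yl]-4-(trimethylsilyl)but-3-yn-2-olate acetonide (not isolated) | CC1(C)O[C@@H]2C[C@H](C)C=C([C@](C)(C#C[Si](C)(C)C)[O-])C[C@@H]2C(C)(C)O1.[Li+] | intermediate
18 | (2S)-2-[(3S,5R,6S)-5-hydroxy-6-(2-hydroxypropan-2-yl)-3-methylcyclohept-1-en-1-yl]but-3-yn-2-ol acetonide | CC1(C)O[C@@H]2C[C@H](C)C=C([C@](C)(C#C)O)C[C@@H]2C(C)(C)O1 | intermediate
19 | pivaloyl chloride | CC(C)(C)C(=O)Cl | starting material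
20 | lithium alkoxide of 18 (not isolated) | CC1(C)O[C@@H]2C[C@H](C)C=C([C@](C)(C#C)[O-])C[C@@H]2C(C)(C)O1.[Li+] | intermediate
21 | (2S)-2-[(3S,5R,6S)-5-hydroxy-6-(2-hydroxypropan-2-yl)-3-methylcyclohept-1-en-1-yl]but-3-yn-2-yl pivalate acetonide | CC1(C)O[C@@H]2C[C@H](C)C=C([C@](C)(C#C)OC(=O)C(C)(C)C)C[C@@H]2C(C)(C)O1 | intermediate
22 | 8β,11-(isopropylidenedioxy)-1βH-guaia-2,4-dien-3-yl pivalate (not isolated) | CC1(C)O[C@@H]2C[C@H](C)[C@H]3C=C(OC(=O)C(C)(C)C)C(C)=C3C[C@@H]2C(C)(C)O1 | intermediate
23 | (1R,7S,8R,10S)-8,11-(isopropylidenedioxy)guai-4-en-3-one | CC1(C)O[C@@H]2C[C@H](C)[C@H]3CC(=O)C(C)=C3C[C@@H]2C(C)(C)O1 | intermediate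
24 | (1R,7S,8R,10S)-8,11-dihydroxyguai-4-en-3-one | O[C@@H]1C[C@H](C)[C@H]2CC(=O)C(C)=C2C[C@@H]1C(C)(C)O | intermediate
25 | methacryloyl chloride | C=C(C)C(=O)Cl | starting material
26 | (1R,7S,8R,10S)-11-hydroxy-8-(methacryloyloxy)guai-4-en-3-one | C=C(C)C(=O)O[C@@H]1C[C@H](C)[C@H]2CC(=O)C(C)=C2C[C@@H]1C(C)(C)O | intermediate
27 | acetic anhydride | CC(=O)OC(C)=O | starting material
28 | (1R,7S,8R,10S)-11-acetoxy-8-(methacryloyloxy)guai-4-en-3-one, CNP0318307.1 | C=C(C)C(=O)O[C@@H]1C[C@H](C)[C@H]2CC(=O)C(C)=C2C[C@@H]1C(C)(C)OC(C)=O | target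

**Step count and risks**
Total step count: 16. Longest linear sequence: 16 steps, from 1 to 28.

Steps most likely to fail:

1. Step 13 (key step). The doubly activated tertiary C4–O bond may ionise and lose a proton to a conjugated dienyne faster than the concerted shift and ring closure, or facial control at C1 may erode if a free, planar cation forms. Fallback, setting out from 15 and returning at 23: the ynone is reduced under reagent control with BH3·SMe2 and (R)-2-methyl-CBS-oxazaborolidine (alkynyl as the small group) to the silylated secondary propargylic alcohol F1. K2CO3 in MeOH then gives the terminal secondary propargylic alcohol F2, and pivaloyl chloride with Et3N and DMAP gives the secondary pivalate F3, the substrate class for which the gold cyclisation and its chirality transfer are best documented. Ph3PAuCl/AgSbF6 in wet MeCN should give the C4-unsubstituted enone F4, and iodine with pyridine in CH2Cl2 the 4-iodoenone F5. Suzuki coupling with trimethylboroxine (Pd(PPh3)4 as the zerovalent palladium source, K2CO3, dioxane, 90 °C) then installs C15 and gives 23.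

2. Step 11. Methyl addition to the ynone carbonyl may be unselective or may prefer the other face, so that the 4S carbinol is the minor epimer. Fallback, setting out from 13 and returning at 18: MeMgBr in THF at 0 °C converts the Weinreb amide into the methyl ketone F6, and ethynylmagnesium bromide (THF, −78 → 0 °C) then adds to the acetyl carbonyl. Because the two C4 substituents now arrive in the reverse order, the same facial preference should give the opposite C4 configuration, and 18 is reached without a silyl group.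

3. Step 2. Deconjugation may stay incomplete or revert during quench and handling, and the C11 alkoxide may add intramolecularly to C9 of the enone, so that little β,γ-enone reaches the directed epoxidation. Fallback, setting out from 1 and returning at 6: carvone is deprotonated with MeMgBr and catalytic FeCl3 and silylated with Me3SiCl to the through-conjugated silyl dienol ether F7. Vinylogous Rubottom oxidation with dimethyldioxirane attacks C8 anti to the isopropenyl group and gives trans-4-hydroxycarvone F8. Mitsunobu inversion with 4-nitrobenzoic acid (PPh3, DIAD) gives the cis 4-nitrobenzoate F9, and K2CO3 in MeOH gives cis-4-hydroxycarvone F10. The Mukaiyama hydration of step 1 applied to F10 then gives 6.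

**Further compounds**
F1 | step 13 | 1-[(3S,5R,6S)-5-hydroxy-6-(2-hydroxypropan-2-yl)-3-methylcyclohept-1-en-1-yl]-3-(trimethylsilyl)prop-2-yn-1-ol acetonide, carbinol configured as in 18 with H in place of methyl | CC1(C)O[C@@H]2C[C@H](C)C=C([C@H](C#C[Si](C)(C)C)O)C[C@@H]2C(C)(C)O1
F2 | step 13 | (1S)-1-[(3S,5R,6S)-5-hydroxy-6-(2-hydroxypropan-2-yl)-3-methylcyclohept-1-en-1-yl]prop-2-yn-1-ol acetonide | CC1(C)O[C@@H]2C[C@H](C)C=C([C@H](C#C)O)C[C@@H]2C(C)(C)O1
F3 | step 13 | (1S)-1-[(3S,5R,6S)-5-hydroxy-6-(2-hydroxypropan-2-yl)-3-methylcyclohept-1-en-1-yl]prop-2-yn-1-yl pivalate acetonide | CC1(C)O[C@@H]2C[C@H](C)C=C([C@H](C#C)OC(=O)C(C)(C)C)C[C@@H]2C(C)(C)O1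
F4 | step 13 | 8β,11-(isopropylidenedioxy)-15-nor-1βH-guai-4-en-3-one | CC1(C)O[C@@H]2C[C@H](C)[C@H]3CC(=O)C=C3C[C@@H]2C(C)(C)O1
F5 | step 13 | 4-iodo-8β,11-(isopropylidenedioxy)-15-nor-1βH-guai-4-en-3-one | CC1(C)O[C@@H]2C[C@H](C)[C@H]3CC(=O)C(I)=C3C[C@@H]2C(C)(C)O1
F6 | step 11 | 1-[(3S,5R,6S)-5-hydroxy-6-(2-hydroxypropan-2-yl)-3-methylcyclohept-1-en-1-yl]ethan-1-one acetonide | CC1(C)O[C@@H]2C[C@H](C)C=C(C(C)=O)C[C@@H]2C(C)(C)O1
F7 | step 2 | (5S)-2-methyl-5-(prop-1-en-2-yl)-1-(trimethylsilyloxy)cyclohexa-1,3-diene | CC1=C(O[Si](C)(C)C)C[C@@H](C=C1)C(C)=C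
F8 | step 2 | trans-4-hydroxycarvone, (4S,5R)-4-hydroxy-2-methyl-5-(prop-1-en-2-yl)cyclohex-2-en-1-one | O[C@H]1C=C(C)C(=O)C[C@@H]1C(C)=C
F9 | step 2 | cis-4-(4-nitrobenzoyloxy)carvone, (1R,6R)-3-methyl-4-oxo-6-(prop-1-en-2-yl)cyclohex-2-en-1-yl 4-nitrobenzoate | O=C(O[C@@H]1C=C(C)C(=O)C[C@@H]1C(C)=C)c1ccc(cc1)[N+](=O)[O-]
F10 | step 2 | cis-4-hydroxycarvone, (4R,5R)-4-hydroxy-2-methyl-5-(prop-1-en-2-yl)cyclohex-2-en-1-one | O[C@@H]1C=C(C)C(=O)C[C@@H]1C(C)=C
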